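**Plan**

- Locants: ring A = C1 (quaternary, CH3), C2, C3, C4 (OH, i-Pr), C5 (H); ring B = C1, C5, C6 (O-aroyl), C7, C8 (=C14H2), C9 (OH), C10. Bicyclic compounds are named with these daucane locants.
- Cuts, in order: the aroyl–O6 ester; C8–C9 of ring B (alkenyl iodide + aldehyde, C9 passing through the ketone); C4–isopropyl; then C1–C10 and C5–C6 together.
- Enabling feature: C4, C5, C1 and C6 of ring A are the carbonyl, α-, β- and carbinol carbons of a 2-(1-hydroxyalkyl)-3,3-disubstituted cyclopentanone, the aldol-trapped conjugate adduct of a 3-methylcyclopentenone.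
- Forward: ring A is bought as the enone. One flask joins the C10–C9 arm (as a 1-silylvinyl group) to C1 and the C6–C7–C8 iodoalkene arm to C5. Isopropyl is then added at C4, O6 is acylated, and ring B is closed last by chromium-mediated C8–C9 coupling.
- Stereochemistry: C1 from the chiral copper–carbene catalyst; C5 by aldehyde approach anti to the silylvinyl group; C6 from the chair aldol transition state of the ring (E)-enolate; C4 by addition anti to the C5 side chain; C9 by hydride delivery anti to the C1 methyl.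

Key step: step 4

Assumption: the ligand precursor L*–H is the zwitterionic 4,5-diphenylimidazolinium salt carrying N-(2,6-diethylphenyl) and N′-(2-sulfonatophenyl) groups; the enantiomer that gives the (3S) adduct is chosen by analogy with this catalyst class on other 3-substituted cyclopentenones.

**Route**

Step 1
Reactants: 1 ethynyltrimethylsilane
Product: 2 diisobutyl[1-(trimethylsilyl)ethenyl]aluminium (kept as a stock solution)
Conditions: i-Bu2AlH (1.0 equiv), hexanes/THF 5:1, 55 °C, 2 h
Reagents that add atoms: diisobutylaluminium hydride, CC(C)C[AlH]CC(C)C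
Why: Hydroalumination adds Al–H syn across the silylalkyne and, with THF present, should place aluminium on the silicon-bearing carbon, where silicon stabilises the developing carbanion, giving the 1-silylvinyl alane directly.

Step 2
Reactants: 3 but-3-yn-1-ol
Product: 4 3-iodobut-3-en-1-ol
Conditions: NaI, TMSCl, H2O (0.5 equiv), MeCN, 22 °C
Reagents that add atoms: sodium iodide, [Na+].[I-]
Why: Markovnikov hydroiodination by HI generated in the flask should add to the terminal alkyne through the more substituted vinyl cation and give the 2-iodoalkene without touching the alcohol.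

Step 3
Reactants: 4 3-iodobut-3-en-1-ol
Product: 5 3-iodobut-3-enal
Conditions: DMP, CH2Cl2, 0 °C; pentane, filtration through Celite; solution used the same day
Reagents that add atoms: none
Why: Dess–Martin oxidation of a primary alcohol stops at the aldehyde under neutral, non-aqueous conditions and, run cold and base-free, should keep the β,γ-alkene out of conjugation.

Step 4
Reactants: 6 3-methylcyclopent-2-en-1-one; 2 diisobutyl[1-(trimethylsilyl)ethenyl]aluminium; 5 3-iodobut-3-enal
Product: 9 (2S,3S)-2-[(1S)-1-hydroxy-3-iodobut-3-en-1-yl]-3-methyl-3-[1-(trimethylsilyl)ethenyl]cyclopentan-1-one, via aluminium enolate 7 (not isolated), via lithium aluminate enolate 8 (not isolated)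
Conditions: Cu(OTf)2 (5 mol %), L*–H (5 mol %) pre-treated with Ag2O (2.5 mol %), 2 (1.5 equiv), THF, −78 → 22 °C; then MeLi (1.5 equiv), −78 °C; then 5 (3 equiv), −78 °C; aq. KNaC4H4O6
Reagents that add atoms: none
Why: The chiral carbene–copper catalyst formed from Cu(OTf)2 and L* takes the 1-silylvinyl group from aluminium and delivers it 1,4 to the enone β-carbon C1 (alkenyl transfer to copper, π-complexation, conjugate oxidative addition to a trivalent copper intermediate, reductive elimination), releasing the regiodefined aluminium enolate 7; MeLi converts it into the more nucleophilic aluminate 8, whose C5 adds to the aldehyde through a closed chair transition state. The closest known reaction types are the copper-catalysed enantioselective conjugate addition of silicon-substituted alkenylaluminium reagents to 3-substituted cyclopentenones and the aldol trapping of conjugate-addition enolates in three-component couplings. No ring is closed: the step forms the two bonds C1–C10 and C5–C6 on the preformed ring A. C1 is controlled by the chiral ligand, C5 by approach of the aldehyde anti to the bulky silylvinyl group on the neighbouring quaternary carbon (syn to the methyl group), and C6 by the chair transition state, in which the ring-locked (E)-enolate and an equatorial aldehyde substituent give the anti (5S,6S) relation. The step needs 1,4- over 1,2-addition and alkenyl over isobutyl transfer (copper catalysis, faster transfer of the sp2 ligand), a single enolate regioisomer (fixed by the conjugate addition and held at −78 °C) and addition rather than proton transfer to the α-acidic aldehyde (low temperature, excess aldehyde, an aluminate less basic than a lithium enolate).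

Step 5
Reactants: 9 (2S,3S)-2-[(1S)-1-hydroxy-3-iodobut-3-en-1-yl]-3-methyl-3-[1-(trimethylsilyl)ethenyl]cyclopentan-1-one
Product: 10 (2S,3R)-3-ethenyl-2-[(1S)-1-hydroxy-3-iodobut-3-en-1-yl]-3-methylcyclopentan-1-one
Conditions: CF3CO2H (5 equiv), CH2Cl2, 0 → 22 °C; aq. NaHCO3/MeOH work-up
Reagents that add atoms: none
Why: Protodesilylation of a vinylsilane proceeds by ipso protonation to a β-silyl-stabilised cation that loses the trimethylsilyl group, and it is placed here because the ketone stage has no acid-labile tertiary alcohol, while the electron-poor iodoalkene and the hindered ketol are expected to persist and no stereocentre is touched.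

Step 6
Reactants: 10 (2S,3R)-3-ethenyl-2-[(1S)-1-hydroxy-3-iodobut-3-en-1-yl]-3-methylcyclopentan-1-one
Product: 11 (2S,3R)-3-ethenyl-2-[(1S)-3-iodo-1-(triethylsilyloxy)but-3-en-1-yl]-3-methylcyclopentan-1-one
Conditions: TESOTf, 2,6-lutidine, CH2Cl2, −78 °C
Reagents that add atoms: triethylsilyl trifluoromethanesulfonate, CC[Si](CC)(CC)OS(=O)(=O)C(F)(F)F
Why: Silyl ether formation with a silyl triflate and a hindered pyridine base at −78 °C is fast and mild enough to avoid retro-aldol cleavage or elimination of the β-hydroxy ketone.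

Step 7
Reactants: 11 (2S,3R)-3-ethenyl-2-[(1S)-3-iodo-1-(triethylsilyloxy)but-3-en-1-yl]-3-methylcyclopentan-1-one
Product: 12 (1R,2S,3R)-3-ethenyl-2-[(1S)-3-iodo-1-(triethylsilyloxy)but-3-en-1-yl]-3-methyl-1-(propan-2-yl)cyclopentan-1-ol
Conditions: i-PrMgCl, CeCl3 (anhydrous), THF, −78 → −40 °C; aq. NH4Cl
Reagents that add atoms: isopropylmagnesium chloride, CC(C)[Mg]Cl
Why: Organocerium 1,2-addition uses a weakly basic, strongly oxophilic isopropyl reagent that should suppress enolisation and β-hydride reduction of the hindered ketone and leave the alkenyl iodide unexchanged at low temperature, and it attacks C4 from the face opposite the bulky adjacent C5 side chain, so the new hydroxyl is cis to that chain (4R).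

Step 8
Reactants: 12 (1R,2S,3R)-3-ethenyl-2-[(1S)-3-iodo-1-(triethylsilyloxy)but-3-en-1-yl]-3-methyl-1-(propan-2-yl)cyclopentan-1-ol
Product: 13 (1R,2S,3R)-3-ethenyl-2-[(1S)-1-hydroxy-3-iodobut-3-en-1-yl]-3-methyl-1-(propan-2-yl)cyclopentan-1-ol
Conditions: TBAF, AcOH, THF, 0 → 22 °C
Reagents that add atoms: none
Why: Fluoride desilylation buffered with acetic acid removes the triethylsilyl ether without base-induced dehydrohalogenation of the iodoalkene.

Step 9
Reactants: 14 4-hydroxybenzoic acid
Product: 16 4-{[tri(propan-2-yl)silyl]oxy}benzoic acid, via bis-silylated acid 15 (not isolated)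
Conditions: TIPSCl (2.2 equiv), imidazole, DMF, 22 °C; then K2CO3, THF/MeOH/H2O, 22 °C; aq. HCl to pH 4
Reagents that add atoms: chlorotri(propan-2-yl)silane, CC(C)[Si](Cl)(C(C)C)C(C)C
Why: Silylation of both acidic groups followed by selective hydrolysis of the far more labile silyl ester leaves the aryl triisopropylsilyl ether, a phenol mask expected to survive the later borane oxidation, chromium and hydride steps yet fall to fluoride.

Step 10
Reactants: 13 (1R,2S,3R)-3-ethenyl-2-[(1S)-1-hydroxy-3-iodobut-3-en-1-yl]-3-methyl-1-(propan-2-yl)cyclopentan-1-ol; 16 4-{[tri(propan-2-yl)silyl]oxy}benzoic acid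
Product: 17 (1S)-1-[(1S,2R,5R)-2-ethenyl-5-hydroxy-2-methyl-5-(propan-2-yl)cyclopentyl]-3-iodobut-3-en-1-yl 4-{[tri(propan-2-yl)silyl]oxy}benzoate
Conditions: DCC, DMAP, CH2Cl2, 22 °C
Reagents that add atoms: none
Why: Steglich esterification through the acylpyridinium ion should acylate the secondary C6 hydroxyl only, the tertiary C4 hydroxyl being too hindered, and installing the ester before ring closure avoids any later need to distinguish O6 from O9.

Step 11
Reactants: 17 (1S)-1-[(1S,2R,5R)-2-ethenyl-5-hydroxy-2-methyl-5-(propan-2-yl)cyclopentyl]-3-iodobut-3-en-1-yl 4-{[tri(propan-2-yl)silyl]oxy}benzoate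
Product: 19 (1S)-1-[(1S,2R,5R)-2-hydroxy-5-(2-hydroxyethyl)-5-methyl-2-(propan-2-yl)cyclopentyl]-3-iodobut-3-en-1-yl 4-{[tri(propan-2-yl)silyl]oxy}benzoate, via B-alkyl-9-BBN adduct 18 (not isolated)
Conditions: 9-BBN (3 equiv), THF, 0 → 22 °C; then NaBO3·4H2O, THF/H2O, 22 °C
Reagents that add atoms: sodium perborate tetrahydrate (NaBO3·4H2O), [Na+].[O-]OB=O.O.O.O.O
Why: Hydroboration–oxidation with 9-BBN adds anti-Markovnikov to the monosubstituted vinyl group much faster than to the electron-poor 1,1-disubstituted iodoalkene, and the mildly basic perborate oxidation should spare the aryl ester and the aryl silyl ether.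

Step 12
Reactants: 19 (1S)-1-[(1S,2R,5R)-2-hydroxy-5-(2-hydroxyethyl)-5-methyl-2-(propan-2-yl)cyclopentyl]-3-iodobut-3-en-1-yl 4-{[tri(propan-2-yl)silyl]oxy}benzoate
Product: 20 (1S)-1-[(1S,2R,5R)-2-hydroxy-5-methyl-5-(2-oxoethyl)-2-(propan-2-yl)cyclopentyl]-3-iodobut-3-en-1-yl 4-{[tri(propan-2-yl)silyl]oxy}benzoate
Conditions: DMP, pyridine, CH2Cl2, 0 → 22 °C
Reagents that add atoms: none
Why: Dess–Martin oxidation takes the primary alcohol to the aldehyde and leaves the tertiary alcohol untouched, and no lactol can form because the C4 hydroxyl and the C10 chain lie trans across ring A.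

Step 13
Reactants: 20 (1S)-1-[(1S,2R,5R)-2-hydroxy-5-methyl-5-(2-oxoethyl)-2-(propan-2-yl)cyclopentyl]-3-iodobut-3-en-1-yl 4-{[tri(propan-2-yl)silyl]oxy}benzoate
Product: 22 (1R,4R,5S,6S)-4,9-dihydroxydauc-8(14)-en-6-yl 4-{[tri(propan-2-yl)silyl]oxy}benzoate (trans-fused; both C9 epimers), via alkenylchromium dichloride 21 (not isolated)
Conditions: CrCl2 (6 equiv), NiCl2 (5 mol %), DMSO/THF, 22 °C, 0.005 M
Reagents that add atoms: none
Why: In the Nozaki–Hiyama–Kishi reaction zerovalent nickel inserts into the alkenyl C–I bond and passes the alkenyl group to chromium, and the trivalent alkenylchromium species should add to the aldehyde in preference to the ester and in the presence of the free hydroxyl, closing the seven-membered ring B at high dilution with the alkene exocyclic; the C9 configuration is not relied upon because it is reset in the next two steps.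

Step 14
Reactants: 22 (1R,4R,5S,6S)-4,9-dihydroxydauc-8(14)-en-6-yl 4-{[tri(propan-2-yl)silyl]oxy}benzoate
Product: 23 (1R,4R,5S,6S)-4-hydroxy-9-oxodauc-8(14)-en-6-yl 4-{[tri(propan-2-yl)silyl]oxy}benzoate
Conditions: DMP, pyridine, CH2Cl2, 0 °C; used without storage
Reagents that add atoms: none
Why: Dess–Martin oxidation of the allylic alcohol converts both C9 epimers into one α-methylene ketone while the tertiary alcohol, ester and silyl ether stay intact.

Step 15
Reactants: 23 (1R,4R,5S,6S)-4-hydroxy-9-oxodauc-8(14)-en-6-yl 4-{[tri(propan-2-yl)silyl]oxy}benzoate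
Product: 24 (1R,4R,5S,6S,9R)-4,9-dihydroxydauc-8(14)-en-6-yl 4-{[tri(propan-2-yl)silyl]oxy}benzoate
Conditions: NaBH4, CeCl3·7H2O, MeOH, −78 °C
Reagents that add atoms: none
Why: Luche reduction gives 1,2-reduction of the α-methylene ketone, and hydride should reach C9 from the face opposite the axial C1 methyl group (1,3 to C9), placing the new hydroxyl cis to that methyl (9R), as in hydride reductions of ring ketones 1,3 to an angular methyl.

Step 16
Reactants: 24 (1R,4R,5S,6S,9R)-4,9-dihydroxydauc-8(14)-en-6-yl 4-{[tri(propan-2-yl)silyl]oxy}benzoate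
Product: 25 (1R,4R,5S,6S,9R)-4,9-dihydroxydauc-8(14)-en-6-yl 4-hydroxybenzoate (CNP0164257.2)
Conditions: TBAF, AcOH, THF, 0 °C
Reagents that add atoms: none
Why: Fluoride cleaves the aryl silyl ether within minutes at 0 °C, and the acetic acid buffer should prevent ester cleavage or acyl migration by the liberated phenoxide.

**Compound list**

1 | ethynyltrimethylsilane | C#C[Si](C)(C)C | starting material
2 | diisobutyl[1-(trimethylsilyl)ethenyl]aluminium | C=C([Si](C)(C)C)[Al](CC(C)C)CC(C)C | intermediate
3 | but-3-yn-1-ol | C#CCCO | starting material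
4 | 3-iodobut-3-en-1-ol | C=C(I)CCO | intermediate
5 | 3-iodobut-3-enal | C=C(I)CC=O | intermediate
6 | 3-methylcyclopent-2-en-1-one | CC1=CC(=O)CC1 | starting material
7 | diisobutyl({(3S)-3-methyl-3-[1-(trimethylsilyl)ethenyl]cyclopent-1-en-1-yl}oxy)aluminium | C=C([Si](C)(C)C)[C@@]1(C)CCC(O[Al](CC(C)C)CC(C)C)=C1 | intermediate (not isolated)
8 | lithium diisobutyl(methyl)({(3S)-3-methyl-3-[1-(trimethylsilyl)ethenyl]cyclopent-1-en-1-yl}oxy)aluminate | [Li+].C=C([Si](C)(C)C)[C@@]1(C)CCC(O[Al-](C)(CC(C)C)CC(C)C)=C1 | intermediate (not isolated)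
9 | (2S,3S)-2-[(1S)-1-hydroxy-3-iodobut-3-en-1-yl]-3-methyl-3-[1-(trimethylsilyl)ethenyl]cyclopentan-1-one | C=C(I)C[C@H](O)[C@@H]1[C@](C)(CCC1=O)C(=C)[Si](C)(C)C | intermediate
10 | (2S,3R)-3-ethenyl-2-[(1S)-1-hydroxy-3-iodobut-3-en-1-yl]-3-methylcyclopentan-1-one | C=C(I)C[C@H](O)[C@@H]1[C@](C)(CCC1=O)C=C | intermediate
11 | (2S,3R)-3-ethenyl-2-[(1S)-3-iodo-1-(triethylsilyloxy)but-3-en-1-yl]-3-methylcyclopentan-1-one | C=C(I)C[C@H](O[Si](CC)(CC)CC)[C@@H]1[C@](C)(CCC1=O)C=C | intermediate
12 | (1R,2S,3R)-3-ethenyl-2-[(1S)-3-iodo-1-(triethylsilyloxy)but-3-en-1-yl]-3-methyl-1-(propan-2-yl)cyclopentan-1-ol | C=C(I)C[C@H](O[Si](CC)(CC)CC)[C@@H]1[C@](C)(CC[C@@]1(O)C(C)C)C=C | intermediate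
13 | (1R,2S,3R)-3-ethenyl-2-[(1S)-1-hydroxy-3-iodobut-3-en-1-yl]-3-methyl-1-(propan-2-yl)cyclopentan-1-ol | C=C(I)C[C@H](O)[C@@H]1[C@](C)(CC[C@@]1(O)C(C)C)C=C | intermediate
14 | 4-hydroxybenzoic acid | O=C(O)c1ccc(O)cc1 | starting material
15 | tri(propan-2-yl)silyl 4-{[tri(propan-2-yl)silyl]oxy}benzoate | CC(C)[Si](Oc1ccc(cc1)C(=O)O[Si](C(C)C)(C(C)C)C(C)C)(C(C)C)C(C)C | intermediate (not isolated)
16 | 4-{[tri(propan-2-yl)silyl]oxy}benzoic acid | CC(C)[Si](Oc1ccc(cc1)C(=O)O)(C(C)C)C(C)C | intermediate
17 | (1S)-1-[(1S,2R,5R)-2-ethenyl-5-hydroxy-2-methyl-5-(propan-2-yl)cyclopentyl]-3-iodobut-3-en-1-yl 4-{[tri(propan-2-yl)silyl]oxy}benzoate | C=C(I)C[C@H](OC(=O)c1ccc(O[Si](C(C)C)(C(C)C)C(C)C)cc1)[C@@H]1[C@](C)(CC[C@@]1(O)C(C)C)C=C | intermediate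
18 | 9-borabicyclo[3.3.1]nonan-9-yl adduct of 17 at the terminal vinyl carbon (C10H2–C9H2–B) | C=C(I)C[C@H](OC(=O)c1ccc(O[Si](C(C)C)(C(C)C)C(C)C)cc1)[C@@H]1[C@](C)(CC[C@@]1(O)C(C)C)CCB1C2CCCC1CCC2 | intermediate (not isolated)
19 | (1S)-1-[(1S,2R,5R)-2-hydroxy-5-(2-hydroxyethyl)-5-methyl-2-(propan-2-yl)cyclopentyl]-3-iodobut-3-en-1-yl 4-{[tri(propan-2-yl)silyl]oxy}benzoate | C=C(I)C[C@H](OC(=O)c1ccc(O[Si](C(C)C)(C(C)C)C(C)C)cc1)[C@@H]1[C@](C)(CC[C@@]1(O)C(C)C)CCO | intermediate
20 | (1S)-1-[(1S,2R,5R)-2-hydroxy-5-methyl-5-(2-oxoethyl)-2-(propan-2-yl)cyclopentyl]-3-iodobut-3-en-1-yl 4-{[tri(propan-2-yl)silyl]oxy}benzoate | C=C(I)C[C@H](OC(=O)c1ccc(O[Si](C(C)C)(C(C)C)C(C)C)cc1)[C@@H]1[C@](C)(CC[C@@]1(O)C(C)C)CC=O | intermediate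
21 | alkenylchromium dichloride derived from 20 (CrCl2 in place of iodine at C8) | C=C([Cr](Cl)Cl)C[C@H](OC(=O)c1ccc(O[Si](C(C)C)(C(C)C)C(C)C)cc1)[C@@H]1[C@](C)(CC[C@@]1(O)C(C)C)CC=O | intermediate (not isolated)
22 | (1R,4R,5S,6S)-4,9-dihydroxydauc-8(14)-en-6-yl 4-{[tri(propan-2-yl)silyl]oxy}benzoate, both C9 epimers | C=C1C[C@H](OC(=O)c2ccc(O[Si](C(C)C)(C(C)C)C(C)C)cc2)[C@@H]2[C@](C)(CC[C@@]2(O)C(C)C)CC1O | intermediate
23 | (1R,4R,5S,6S)-4-hydroxy-9-oxodauc-8(14)-en-6-yl 4-{[tri(propan-2-yl)silyl]oxy}benzoate | C=C1C[C@H](OC(=O)c2ccc(O[Si](C(C)C)(C(C)C)C(C)C)cc2)[C@@H]2[C@](C)(CC[C@@]2(O)C(C)C)CC1=O | intermediate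
24 | (1R,4R,5S,6S,9R)-4,9-dihydroxydauc-8(14)-en-6-yl 4-{[tri(propan-2-yl)silyl]oxy}benzoate | C=C1C[C@H](OC(=O)c2ccc(O[Si](C(C)C)(C(C)C)C(C)C)cc2)[C@@H]2[C@](C)(CC[C@@]2(O)C(C)C)C[C@H]1O | intermediate
25 | (1R,4R,5S,6S,9R)-4,9-dihydroxydauc-8(14)-en-6-yl 4-hydroxybenzoate (trans-fused; 1β-CH3, 4β-OH, 5α-H, 6α-ester, 9β-OH) | C=C1C[C@H](OC(=O)c2ccc(O)cc2)[C@@H]2[C@](C)(CC[C@@]2(O)C(C)C)C[C@H]1O | target

**Step count**

Total: 16 steps. Longest linear sequence: 14 steps (3 to 25 through steps 2–8 and 10–16); steps 1 and 9 are side branches.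

**Steps most likely to fail**

1. Step 4. The basic aluminate enolate may take a proton from the α-acidic, β,γ-unsaturated aldehyde (enolisation and isomerisation into conjugation) instead of adding to it. The hindered enolate next to the quaternary carbon may react slowly, surplus alanate may transfer its alkenyl group to the aldehyde, and the anti preference may erode. The fallback sets out from aluminium enolate 7 and separates the two bond formations. The conjugate addition is quenched with TMSOTf to give the isolable trimethylsilyl enol ether F1, freed from aluminium residues and surplus alane. MeLi in THF at 0 °C then gives the lithium enolate F2, and ZnCl2 at −78 °C converts it into the less basic chlorozinc enolate F3. Addition of aldehyde 5 at −78 °C through the same closed chair transition state comes back to the route at 9.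

2. Step 7. The isopropyl reagent may enolise the hindered ketone or reduce it by β-hydride transfer, or the addition may stall against the silyloxyalkyl side chain. The fallback sets out from ketol 10 and drops the silyl protection. Excess i-PrMgCl/CeCl3 is added to the free β-hydroxy ketone at −78 °C. The first equivalent forms the cerium aldolate, which chelates and activates the C4 carbonyl and removes the bulk of the silyl group. Attack anti to the C5 chain leads directly to diol 13, where the route is rejoined without 11 and 12.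

3. Step 5. The free β-hydroxy ketone may dehydrate in acid, the C6 hydroxyl may capture the β-silyl cation to give a cyclic ether, or acid may add to the iodoalkene. The fallback sets out from 9 and masks O6 first with an acid-stable group. TIPSOTf/2,6-lutidine gives the triisopropylsilyl ether F4. Protodesilylation with CF3CO2H then gives the vinyl ketone F5, and i-PrMgCl/CeCl3 gives the tertiary alcohol F6. Removal of the silyl ether with TBAF/AcOH at 40 °C comes back to the route at 13.

**Further compounds**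

F1 | step 4 | trimethyl({(3S)-3-methyl-3-[1-(trimethylsilyl)ethenyl]cyclopent-1-en-1-yl}oxy)silane | C=C([Si](C)(C)C)[C@@]1(C)CCC(O[Si](C)(C)C)=C1
F2 | step 4 | lithium (3S)-3-methyl-3-[1-(trimethylsilyl)ethenyl]cyclopent-1-en-1-olate | C=C([Si](C)(C)C)[C@@]1(C)CCC(O[Li])=C1
F3 | step 4 | chlorozinc (3S)-3-methyl-3-[1-(trimethylsilyl)ethenyl]cyclopent-1-en-1-olate | C=C([Si](C)(C)C)[C@@]1(C)CCC(O[Zn]Cl)=C1
F4 | step 5 | (2S,3S)-2-[(1S)-3-iodo-1-{[tri(propan-2-yl)silyl]oxy}but-3-en-1-yl]-3-methyl-3-[1-(trimethylsilyl)ethenyl]cyclopentan-1-one | C=C(I)C[C@H](O[Si](C(C)C)(C(C)C)C(C)C)[C@@H]1[C@](C)(CCC1=O)C(=C)[Si](C)(C)C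
F5 | step 5 | (2S,3R)-3-ethenyl-2-[(1S)-3-iodo-1-{[tri(propan-2-yl)silyl]oxy}but-3-en-1-yl]-3-methylcyclopentan-1-one | C=C(I)C[C@H](O[Si](C(C)C)(C(C)C)C(C)C)[C@@H]1[C@](C)(CCC1=O)C=C
F6 | step 5 | (1R,2S,3R)-3-ethenyl-2-[(1S)-3-iodo-1-{[tri(propan-2-yl)silyl]oxy}but-3-en-1-yl]-3-methyl-1-(propan-2-yl)cyclopentan-1-ol | C=C(I)C[C@H](O[Si](C(C)C)(C(C)C)C(C)C)[C@@H]1[C@](C)(CC[C@@]1(O)C(C)C)C=C
F0 | step 7 | none | none
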